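If the electrophile is lost in proportion to what is left, I should reckon with the logarithm of the fraction left and not with the fraction made. Here is what is known and asked.

| flask | electrophile | nucleophile | gas | remark | time |
|---|---|---|---|---|---|
| Monday's | 13 mM | 24 mM (fed, over 10 h) | 2.7 mM (held) | run made earlier |  |
| Tuesday's | 10 mM | 24 mM (fed, over 10 h) | 2.7 mM (held) | run made earlier |  |
| autumn | 20 mM | 24.0 mM (fed, over 10 h) | 2.7 mM (held) |  | 20 h |
| midnight | 20 mM | 31.0 mM (fed, over 10 h) | 2.7 mM (held) |  | 20 h |

| run | time / h | electrophile / % | target / % |
|---|---|---|---|
| Monday's | 1.33 | 99.8 | 1.2 |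
| Monday's | 2.50 | 98.4 | 1.9 |
| Monday's | 4.00 | 94.8 | 4.6 |
| Monday's | 5.00 | 92.3 | 7.2 |
| Monday's | 6.00 | 89.7 | 8.7 |
| Monday's | 8.00 | 81.7 | 13.5 |
| Tuesday's | 0.500 | 100.1 | 0.1 |
| Tuesday's | 1.33 | 100.1 | 1.2 |
| Tuesday's | 2.50 | 97.5 | 1.9 |
| Tuesday's | 4.00 | 95.0 | 4.2 |
| Tuesday's | 5.00 | 92.1 | 6.1 |
| Tuesday's | 8.00 | 81.4 | 13.3 |

(readings scatter by 0.5 percentage points)

- the analysis behind the earlier runs scatters by 0.5 percentage points, standard deviation
- at the start none of the gas is in solution

1. part of the electrophile that has reacted at the end, autumn
2. part of the electrophile that has reacted at the end, midnight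
3. what raising the concentration of nucleophile from its lowest to its highest value here does to the part of the electrophile that has reacted (changes below 5 percentage points count as none) (it rises / no change / it falls)

Monday's and Tuesday's percentages agree within the scatter at different charges, so the loss is first order in electrophile. I define exposure as the area under c(nucleophile) against time, counted as if none were consumed: a triangle during the steady feed, then a rectangle. On Monday, exposure at 8.00 h is 276 M·s, and 81.7% of the electrophile remains. The logarithm of that fraction, sign dropped, divided by the exposure gives 2.63 L mol⁻¹ h⁻¹, the loss per unit of exposure. As a check, it predicts 92.4% left at 5.00 h, and Monday reads 92.3%.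

The bench rule treats the electrophile as pseudo-first-order, with exposure as its clock. By my reckoning, autumn reaches 1300 M·s and 61.2% reacts, while midnight reaches 1670 M·s and 70.6% reacts. But the rule ignores consumed nucleophile, so the ratio of electrophile to nucleophile charged marks its border. That ratio is 0.542 on Monday and 0.417 on Tuesday, but 0.833 in autumn and 0.645 at midnight. I therefore take my two figures as too high.

The forecast differs from them, with 52% for autumn, 62% for midnight, and it rises, on the grounds “k ≈ 0.0028 mM⁻¹h⁻¹ with 1:1 consumption”.

The flasks give 53.0% for autumn and 62.4% for midnight, and it rises by 9.4 percentage points.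

    electrophile + nucleophile → acid set free + target (k = 3.00 L mol⁻¹ h⁻¹)
    nucleophile + acid set free ⇌ protonated nucleophile, settled at all times (K = 930 L mol⁻¹)
    acid set free + free base ⇌ salt of the base, settled at all times (K = 5.40 × 10⁵ L mol⁻¹)
    target → over-reaction product (k = 0.130 h⁻¹)
    acid set free + free base ⇌ idle adduct, settled at all times (K = 3200 L mol⁻¹)
    gas ⇌ free base, rate k6*(csat - [free base]) (kL = 0.250 h⁻¹)

Midnight ends 9.4 points higher than autumn because of the difference in concentration of nucleophile: with that difference taken away, midnight's flask gives 53.0% in place of 62.4%. Neither does midnight's figure mark a stopping point: at 20 h, that flask still holds 38% of its electrophile and 56.5% of its nucleophile, and left until 200 h it reaches 99.9%.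

Take midnight's flask with 12 mM of electrophile. Its ratio of 0.387 lies below both earlier runs, so I use the rule as it stands, and 2.63 L mol⁻¹ h⁻¹ with exposure 1670 M·s gives 70.6% reacted. The computed result is 68.2%.

Readings and results stem from a simulated flask for an exercise.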